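1. Retrosynthesis (prostanoid numbering: ester carbon C1, chain to C7, ring C8–C12, ketone C9, Cl on C10, OAc on C12, octenyl chain C13–C20): remove the C12 acetate, return the 5E,7E-diene to a C6≡C7 alkyne on an sp3 C8, then cut the ring bond C8–C12.
2. Enabling feature: ring atoms C9(=O)–C10(Cl)=C11–C12(O) are an oxidised 3-chlorofuran (furan oxygen = ketone oxygen, furan C2–C5 = C9–C12) whose exocyclic carbinol carbon is C8, so a 2-furyl propargylic carbinol already holds all five ring carbons.
3. Further cuts: C7–C8 (acetylide addition to a furfural), furan C5–C13 (allylic alkylation), the formyl carbon and the C–Cl bond, leading back to 3-bromofuran, (Z)-oct-2-en-1-ol and methyl hept-6-ynoate.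
4. Forward order: chlorofuran, 2-formylation, C5 allylation, alkynylation, cyclopentenone formation (the only ring, closed at C8–C12), chain isomerisation, acetylation.
5. Stereochemistry: C12 is fixed in the ring-forming step by the sense of conrotation under a chiral Brønsted acid (C8 is transient and later sp2); 14Z is bought with the allylic alcohol; 5E,7E comes from thermodynamically controlled isomerisation.

Key step: step 6

Assumption: the propargylic carbinol that enters the key step is made and used as the racemate, because its carbinol carbon is planarised on ionisation; its SMILES carries no descriptor at that carbon.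
Assumption: the (R) antipode of the acid catalyst is written in step 6; should it favour the opposite sense of conrotation, the (S) antipode is used.
Remark: the C12 descriptor changes from S (cyclopentenone with sp3 C8) to R (allenone, dienone, target) only because C8 outranks C11 in CIP priority once it is sp2; no bond at C12 is touched.

Step 1
Reactants: 1 3-bromofuran
Product: 3 3-chlorofuran, via 3-furyllithium 2 (not isolated)
Conditions: n-BuLi (pentane), Et2O, −78 °C; C2Cl6, −78 → 0 °C; fractional distillation
Reagents that add atoms: hexachloroethane, ClC(Cl)(Cl)C(Cl)(Cl)Cl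
Why: Bromine–lithium exchange at −78 °C gives the 3-lithio species without equilibration to the 2-lithio isomer, and halophilic attack of the carbanion on hexachloroethane delivers the chloride (halogen–metal exchange followed by electrophilic chlorination).

Step 2
Reactants: 3 3-chlorofuran
Product: 5 3-chlorofuran-2-carbaldehyde, via 3-chloro-2-furyllithium 4 (not isolated)
Conditions: LiN(i-Pr)2, THF, −78 °C; DMF, −78 → 0 °C; H2O
Reagents that add atoms: N,N-dimethylformamide, CN(C)C=O
Why: The amide base removes the most acidic ring proton, C2–H flanked by the ring oxygen and the chlorine (directed α-lithiation), and the furyllithium is formylated by DMF, the hemiaminal alkoxide collapsing to the aldehyde on work-up.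

Step 3
Reactants: 6 (Z)-oct-2-en-1-ol
Product: 7 (Z)-1-bromooct-2-ene
Conditions: CBr4, PPh3, CH2Cl2, 0 °C
Reagents that add atoms: carbon tetrabromide, BrC(Br)(Br)Br
Why: Appel reaction: bromide displaces the alkoxyphosphonium group at the primary carbon (SN2) under neutral, cold conditions, so the Z-alkene should neither migrate nor isomerise.

Step 4
Reactants: 5 3-chlorofuran-2-carbaldehyde; 7 (Z)-1-bromooct-2-ene
Product: 10 3-chloro-5-[(Z)-oct-2-en-1-yl]furan-2-carbaldehyde, via lithium amino alkoxide 8 (not isolated), via 5-lithio amino alkoxide 9 (not isolated)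
Conditions: 1-methylpiperazine, n-BuLi, THF, −78 °C, then 5; n-BuLi, −78 → −40 °C; 7, −78 → 0 °C; H2O
Reagents that add atoms: none
Why: Addition of lithium 4-methylpiperazin-1-ide to the formyl group masks the aldehyde in situ as an α-amino alkoxide, n-BuLi then removes the only remaining furan α-proton (C5; C3 is blocked by chlorine, which does not exchange), and the furyllithium displaces bromide from the primary allylic carbon of 7 (SN2 alkylation, Z-alkene untouched), the aldehyde returning on aqueous work-up (directed lithiation with in situ aldehyde protection).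

Step 5
Reactants: 10 3-chloro-5-[(Z)-oct-2-en-1-yl]furan-2-carbaldehyde; 11 methyl hept-6-ynoate
Product: 13 methyl 8-[3-chloro-5-[(Z)-oct-2-en-1-yl]furan-2-yl]-8-hydroxyoct-6-ynoate (racemic at C8), via alkynyl(methyl)zinc 12 (not isolated)
Conditions: Me2Zn, toluene, 0 °C → rt; then 10, rt; H2O
Reagents that add atoms: none
Why: Me2Zn metalates the terminal alkyne and the alkynylzinc adds to the non-enolisable heteroaryl aldehyde (ligand-free dimethylzinc-mediated alkynylation), a reagent class that leaves the methyl ester, the ring chloride and the skipped alkene alone; the carbinol centre forms as a racemate.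

Step 6
Reactants: 13 methyl 8-[3-chloro-5-[(Z)-oct-2-en-1-yl]furan-2-yl]-8-hydroxyoct-6-ynoate
Product: 14 methyl 7-[(1S,5S)-3-chloro-5-hydroxy-5-[(Z)-oct-2-en-1-yl]-2-oxocyclopent-3-en-1-yl]hept-6-ynoate (alkynyl on C8 and hydroxyl on C12 trans)
Conditions: (R)-3,3'-bis(2,4,6-triisopropylphenyl)-1,1'-binaphthyl-2,2'-diyl N-triflylphosphoramide (10 mol %), H2O (10 equiv), toluene, 40 °C
Reagents that add atoms: water, O
Why: Proposed new method: the chiral acid ionises 13 to a furyl- and alkynyl-stabilised cation, water adds to the octenyl-bearing furan carbon (C12), the hemiketal opens to the 1,4-dihydroxypentadienyl cation C8–C9–C10–C11–C12, and C8–C12 bond formation followed by proton loss gives the 4-hydroxycyclopentenone; the closest known reaction types are the racemic Piancatelli rearrangement of 5-alkyl-2-furylcarbinols and chiral Brønsted acid catalysed aza-Piancatelli and Nazarov cyclisations. The five-membered ring closes by thermal conrotatory 4π electrocyclisation of that cation. Conrotation with the alkynyl group on C8 and the hydroxyl on C12 in the outward positions fixes their trans relation, and the absolute sense of rotation, hence C12, is to come from the phosphoramide anion hydrogen-bonded to the two OH groups of the cation. The step needs water to attack C12 and not the alkyne terminus C6 (Meyer–Schuster pathway): the charge sits mainly on the oxocarbenium carbon C12, which the octenyl group makes tertiary, attack at C8 only returns 13, and the chlorine on the central carbon C10 supports the cation by lone-pair donation. Ester, alkyne and the skipped Z-alkene should tolerate the weakly acidic medium.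

Step 7
Reactants: 14 methyl 7-[(1S,5S)-3-chloro-5-hydroxy-5-[(Z)-oct-2-en-1-yl]-2-oxocyclopent-3-en-1-yl]hept-6-ynoate
Product: 16 methyl (5E,7E)-7-[(5R)-3-chloro-5-hydroxy-5-[(Z)-oct-2-en-1-yl]-2-oxocyclopent-3-en-1-ylidene]hept-5-enoate, via allenone 15 (not isolated)
Conditions: Et3N (0.3 equiv), dry toluene, rt; then PPh3 (0.2 equiv), 40 °C
Reagents that add atoms: none
Why: Et3N removes the doubly activated C8–H and reprotonation at C6 gives the conjugated allenone (propargyl–allenyl prototropy), after which PPh3 adds to the central allene carbon C7 and relays a proton from C5 to C7 before leaving (phosphine-catalysed allenone-to-dienone isomerisation), giving the thermodynamically preferred 5E,7E geometry; C12 is not involved, and a free hydroxyl in a dry, alkoxide-free medium should avoid β-elimination, conjugate hydration and retro-aldol opening.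

Step 8
Reactants: 16 methyl (5E,7E)-7-[(5R)-3-chloro-5-hydroxy-5-[(Z)-oct-2-en-1-yl]-2-oxocyclopent-3-en-1-ylidene]hept-5-enoate
Product: 17 methyl (5E,7E)-7-[(5R)-5-acetoxy-3-chloro-5-[(Z)-oct-2-en-1-yl]-2-oxocyclopent-3-en-1-ylidene]hept-5-enoate (CNP0248978.2)
Conditions: Ac2O, DMAP, Et3N, CH2Cl2, 0 °C → rt
Reagents that add atoms: acetic anhydride, CC(=O)OC(C)=O
Why: DMAP-catalysed acyl transfer (nucleophilic catalysis via the N-acetylpyridinium ion) acetylates the hindered tertiary C12 hydroxyl, and because C8 is now sp2 no enolisable α-hydrogen remains to expel the acetate by E1cB, so C12 keeps its configuration.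

Compound list
1 | 3-bromofuran | Brc1ccoc1 | starting material
2 | 3-furyllithium (not isolated) | [Li]c1ccoc1 | intermediate
3 | 3-chlorofuran | Clc1ccoc1 | intermediate
4 | 3-chloro-2-furyllithium (not isolated) | [Li]c1occc1Cl | intermediate
5 | 3-chlorofuran-2-carbaldehyde | O=Cc1occc1Cl | intermediate
6 | (Z)-oct-2-en-1-ol | CCCCC/C=C\CO | starting material
7 | (Z)-1-bromooct-2-ene | CCCCC/C=C\CBr | intermediate
8 | lithium (3-chlorofuran-2-yl)(4-methylpiperazin-1-yl)methanolate (racemic, not isolated) | [Li]OC(c1occc1Cl)N1CCN(C)CC1 | intermediate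
9 | lithium (3-chloro-5-lithiofuran-2-yl)(4-methylpiperazin-1-yl)methanolate (racemic, not isolated) | [Li]OC(c1oc([Li])cc1Cl)N1CCN(C)CC1 | intermediate
10 | 3-chloro-5-[(Z)-oct-2-en-1-yl]furan-2-carbaldehyde | CCCCC/C=C\Cc1cc(Cl)c(C=O)o1 | intermediate
11 | methyl hept-6-ynoate | C#CCCCCC(=O)OC | starting material
12 | methyl 7-(methylzincio)hept-6-ynoate (not isolated) | C[Zn]C#CCCCCC(=O)OC | intermediate
13 | methyl 8-[3-chloro-5-[(Z)-oct-2-en-1-yl]furan-2-yl]-8-hydroxyoct-6-ynoate (racemic at the carbinol carbon) | CCCCC/C=C\Cc1cc(Cl)c(o1)C(O)C#CCCCCC(=O)OC | intermediate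
14 | methyl 7-[(1S,5S)-3-chloro-5-hydroxy-5-[(Z)-oct-2-en-1-yl]-2-oxocyclopent-3-en-1-yl]hept-6-ynoate | CCCCC/C=C\C[C@@]1(O)C=C(Cl)C(=O)[C@H]1C#CCCCCC(=O)OC | intermediate
15 | methyl 7-[(5R)-3-chloro-5-hydroxy-5-[(Z)-oct-2-en-1-yl]-2-oxocyclopent-3-en-1-ylidene]hept-6-enoate (allenone, both allene-axis isomers, not isolated) | CCCCC/C=C\C[C@@]1(O)C=C(Cl)C(=O)C1=C=CCCCCC(=O)OC | intermediate
16 | methyl (5E,7E)-7-[(5R)-3-chloro-5-hydroxy-5-[(Z)-oct-2-en-1-yl]-2-oxocyclopent-3-en-1-ylidene]hept-5-enoate | CCCCC/C=C\C[C@@]1(O)C=C(Cl)C(=O)/C1=C/C=C/CCCC(=O)OC | intermediate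
17 | methyl (5E,7E)-7-[(5R)-5-acetoxy-3-chloro-5-[(Z)-oct-2-en-1-yl]-2-oxocyclopent-3-en-1-ylidene]hept-5-enoate (12R in prostanoid numbering) | CCCCC/C=C\C[C@@]1(OC(C)=O)C=C(Cl)C(=O)/C1=C/C=C/CCCC(=O)OC | target

Total step count: 8
Longest linear sequence: 7 steps (steps 1, 2, 4, 5, 6, 7, 8 from 3-bromofuran; step 3 is a one-step branch)

Steps most likely to fail

Step 6. The chiral anion may discriminate the two senses of conrotation poorly. The acid may also be too weak to ionise the chlorinated carbinol, so that forcing conditions divert water to the alkyne terminus. Fallback (known chemistry): setting out from 13, the rearrangement is run without asymmetric induction under the classical conditions for 5-alkyl-2-furylcarbinols (ZnCl2, dioxane–H2O, 70 °C). This should give 14 together with its mirror image, methyl 7-[(1R,5R)-3-chloro-5-hydroxy-5-[(Z)-oct-2-en-1-yl]-2-oxocyclopent-3-en-1-yl]hept-6-ynoate F1. The two are separated by preparative chromatography on a chiral stationary phase, and the route is rejoined at 14.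

Step 7. The isomerisation may stall at allenone 15, the phosphine may be trapped by the ring chloro-enone, or the C12 hydroxyl may be lost by conjugate addition–elimination. Fallback: setting out from 14, nucleophilic catalysis is abandoned for a metal-hydride pathway. After the Et3N stage, IrH5(P(i-Pr)3)2 (cat.) in toluene at 60 °C should move the unsaturation by hydrometalation and β-hydride elimination to the E,E-dienone, rejoining the route at 16. No new compound arises (F0).

Step 4. Metalation of the doubly charged amino alkoxide at C5 may be incomplete, the product's doubly activated C13–H may quench unreacted aryllithium, or the bromide may be attacked in the SN2′ sense. Fallback: setting out from 5, the aldehyde is masked as an isolable acetal (ethylene glycol, TsOH, benzene, reflux) to give 2-(3-chlorofuran-2-yl)-1,3-dioxolane F2. n-BuLi in THF at −78 °C should give its 5-lithio derivative, 2-(3-chloro-5-lithiofuran-2-yl)-1,3-dioxolane F3, which is added to an excess of 7 to give 2-[3-chloro-5-[(Z)-oct-2-en-1-yl]furan-2-yl]-1,3-dioxolane F4. Mild hydrolysis (PPTS, acetone–H2O) rejoins the route at 10.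

Further compounds
F1 | step 6 | methyl 7-[(1R,5R)-3-chloro-5-hydroxy-5-[(Z)-oct-2-en-1-yl]-2-oxocyclopent-3-en-1-yl]hept-6-ynoate | CCCCC/C=C\C[C@]1(O)C=C(Cl)C(=O)[C@@H]1C#CCCCCC(=O)OC
F0 | step 7 | none | none
F2 | step 4 | 2-(3-chlorofuran-2-yl)-1,3-dioxolane | Clc1ccoc1C1OCCO1
F3 | step 4 | 2-(3-chloro-5-lithiofuran-2-yl)-1,3-dioxolane | [Li]c1cc(Cl)c(o1)C1OCCO1
F4 | step 4 | 2-[3-chloro-5-[(Z)-oct-2-en-1-yl]furan-2-yl]-1,3-dioxolane | CCCCC/C=C\Cc1cc(Cl)c(o1)C1OCCO1
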